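The earlier runs and the new flask were generated by integration from invented constants, noise included.

The pitfall in your hunch, when you asked me for a quick number, was to read the share at a run's last reading as the share of a finished flask, so I first asked how far through its charge a run had come.

| setting | Thursday's | Tuesday's | theta | gamma | zeta | beta |
|---|---|---|---|---|---|---|
| starting material | 19 mM | 19 mM | 19 mM (fed, over 4.80 min) | 19 mM | 19 mM | 19 mM |
| reagent | 3 equiv | 4.5 equiv | 3.00 equiv | 3.00 equiv | 3.00 equiv | 3.00 equiv (fed, over 4.80 min) |
| remark | run made earlier | run made earlier | all but starting material at the start; starting material goes in evenly over 4.80 min, the run ends at 6.0 min | one stirred flow tank at steady state, fed with the mixture as stated, mean residence time 6.0 min | a closed flask charged with all of it at once and left for 6.0 min | all but reagent at the start; reagent goes in evenly over 4.80 min, the run ends at 6.0 min |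
| time |  |  | 6.0 min |  | 6.0 min | 6.0 min |

- Thursday's (time / min: target / %, side product / %): 0.250: 0, 0; 0.667: 0, 0.9; 1.50: 0.9, 4.5; 4.00: 1.3, 13.8
- Tuesday's (time / s: target / %, side product / %): 10.0: 0, 1.4; 12.0: 0, 0; 30.0: 0.3, 0; 80.0: 0, 5.4

(standard deviation of a reading: 1 percentage point)

- the set-up with the highest share of target in all that became target or side product, at the outlet or at the end ("none" if the first two lie within 2 percentage points) (theta / gamma / zeta / beta / none)
- share of target in all that became target or side product, at the outlet or at the end, theta
- share of target in all that became target or side product, at the outlet or at the end, gamma
- share of target in all that became target or side product, at the outlet or at the end, zeta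
- share of target in all that became target or side product, at the outlet or at the end, beta

- percentages count the starting material that a species holds: one side product counts as two
- the stated concentrations are those of everything mixed, before any reaction; amounts are the same in each set-up
- the feed brings no volume worth counting
- the earlier runs were made in a closed, stirred flask

At its last reading, 4.00 min, Thursday's run held 1.3% target and 13.8% side product, which gave a share of target, the selectivity, of 8.61%. I solved the two ends and joined them: for the early end I drew a straight line through that sum, for the far end I assumed the whole charge, and the time at which the line reaches the whole charge I called the crossing time, 26.5 min. Tuesday's run, with more reagent, read 5.4% side product and 0% target at 80.0 s, where that line stood at 5.03%. Since 6.0 min is shorter than the crossing time, I told you that zeta would be 22.7% of the way along that line. I committed to Thursday's 8.61% for zeta and named no winner, because one reading's scatter could move that share by about 6.6 percentage points, more than the margin of 2 points.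

The forecast differed from me, giving theta 15.5%, gamma 13%, zeta 12% and beta 11.5%, with the words “Theta is best, but the margin is uncertain”. The flasks gave theta 9.71%, gamma 16.1%, zeta 12.9% and beta 11.1%, so gamma came first.

    starting material → intermediate A (k = 0.220 min⁻¹)
    intermediate A ⇌ intermediate B (K = 1.10, k = 0.260 min⁻¹)
    reagent + intermediate B ⇌ target (K = 15.0 M⁻¹, k = 0.950 M⁻¹ min⁻¹)
    starting material + intermediate A → side product (k = 8.00 M⁻¹ min⁻¹)

At 6.0 min zeta held 3.09% target and 20.8% side product, together 23.9% against my 22.7%. In theta the charge had spent 3.60 min in the flask on average, so the crossing time gave 13.6% against the simulated 13.4%. Zeta had not come to rest at 6.0 min, with 21% of its starting material still there. Left for 60.0 min, zeta had 0% starting material, 20.9% target and 28.4% side product, its share went from 12.9% to 42.3%, and theta's share reached 43.2%.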